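**Plan**

Numbering: C1 (alkyne CH) to C15 (ethyl CH3); the oxocene is O/C7–C13. The retrosynthesis cuts, in order: the acetate and C3=C4 (enyne cross-metathesis), C5–C6 (chloroallylboration of a C6 aldehyde), C12–Br (SN2 on a C12 alcohol), C13–C14 (Grignard/silane on a C13 lactone), and finally C11–C12 together with O–C13.
Enabling feature: the ring oxygen is joined through C7–C8 to the chloroalkene carbon C9, and C9=C10(Cl)–C11 is an allyl unit that ends at C12–C13–O. Contracting O/C7/C8/C9 to an oxetane makes the oxocene the product of a strain-releasing 3-oxonia [3,3] shift of a 2-(1-chlorovinyl)oxetane that has captured a ketene at oxygen (four- to eight-membered ring).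
Forward: C6–C9 from ethyl (S)-4-chloro-3-hydroxybutanoate and C10–C11 from vinyl chloride; oxetane by epoxide 4-exo closure; oxocene by ring enlargement with benzyloxyketene (C12–C13); then ethyl, bromide and the C1–C6 side chain.
Stereochemistry: C7 from the chiral pool (inverted once on oxetane closure); temporary C9 by 1,3-syn reduction, relayed to C12 in the key step and inverted on bromination; C13 by hydride addition cis across the ring; C5/C6 by reagent-controlled (Z)-γ-chloroallylboration; Z-enyne by cross-metathesis.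

Key step: step 6

Remark: the target is read as the (3Z,5S,6S,7R,9E,12S,13R) isomer; trimethyl(but-3-en-1-yn-1-yl)silane, vinyl chloride and (+)-B-methoxydiisopinocampheylborane are taken as catalogue chemicals.

**Step 1**
Reactants: 1 ethyl (3S)-4-chloro-3-hydroxybutanoate
Product: 2 (3S)-4-chloro-3-hydroxy-N-methoxy-N-methylbutanamide
Conditions: MeNH(OMe)·HCl (1.5 equiv), iPrMgCl (4.2 equiv), THF, −20 → 0 °C
Reagents that add atoms: N,O-dimethylhydroxylamine hydrochloride, CNOC.Cl
Why: Direct aminolysis of the ester by the chloromagnesium amide (Weinreb amide formation) should proceed at low temperature without closing the chlorohydrin magnesium alkoxide to an epoxide, and the carbinol center is untouched.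

**Step 2**
Reactants: 2 (3S)-4-chloro-3-hydroxy-N-methoxy-N-methylbutanamide; 3 chloroethene (vinyl chloride)
Product: 5 (5S)-2,6-dichloro-5-hydroxyhex-1-en-3-one, via 1-chloro-1-lithioethene 4 (not isolated)
Conditions: 3 (3 equiv), s-BuLi (2.6 equiv), THF/Et2O/pentane 4:1:1, −110 °C; then 2, −110 → −95 °C; inverse quench into cold 1 M HCl
Reagents that add atoms: none
Why: α-Lithiated vinyl chloride, a carbenoid that is stable only below about −100 °C, should add once to the Weinreb amide because the N-methoxy chelate holds the tetrahedral adduct until the acid quench (Weinreb ketone synthesis); the first equivalent only deprotonates the hydroxyl group.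

**Step 3**
Reactants: 5 (5S)-2,6-dichloro-5-hydroxyhex-1-en-3-one
Product: 6 (3R,5S)-2,6-dichlorohex-1-ene-3,5-diol
Conditions: Et2BOMe (1.2 equiv), THF/MeOH 4:1, −78 °C; NaBH4 (1.2 equiv); AcOH, then MeOH co-evaporation
Reagents that add atoms: none
Why: Narasaka–Prasad reduction: the β-hydroxy ketone is locked as a six-membered diethylboron chelate and external hydride adds axially, which should set the new allylic carbinol (3R) 1,3-syn to the resident one and favour 1,2- over 1,4-reduction of the chloro-enone.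

**Step 4**
Reactants: 6 (3R,5S)-2,6-dichlorohex-1-ene-3,5-diol
Product: 8 [(2R,4R)-4-(1-chloroethenyl)oxetan-2-yl]methanol, via epoxy alcohol 7 (not isolated)
Conditions: NaH (2.3 equiv), THF/DMSO 5:1, 0 → 45 °C; aq NH4Cl
Reagents that add atoms: none
Why: Williamson closure of the secondary chlorohydrin should give terminal epoxide 7, which the remaining allylic alkoxide opens at the internal carbon in the 4-exo mode (base-mediated 3,4-epoxy alcohol to oxetane isomerisation) with inversion there, so the 1,3-syn diol becomes the trans-2,4-disubstituted oxetane and frees the primary hydroxyl group.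

**Step 5**
Reactants: 8 [(2R,4R)-4-(1-chloroethenyl)oxetan-2-yl]methanol
Product: 9 tert-butyl{[(2R,4R)-4-(1-chloroethenyl)oxetan-2-yl]methoxy}diphenylsilane
Conditions: TBDPSCl, imidazole, DMF, 0 °C → rt
Reagents that add atoms: tert-butyl(chloro)diphenylsilane, CC(C)(C)[Si](Cl)(c1ccccc1)c1ccccc1
Why: Standard silylation of the primary alcohol gives an ether that should survive ketene, Grignard, silane/Lewis acid and phosphine/CBr4 conditions.

**Step 6**
Reactants: 9 tert-butyl{[(2R,4R)-4-(1-chloroethenyl)oxetan-2-yl]methoxy}diphenylsilane; 10 (benzyloxy)acetyl chloride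
Product: 13 (3R,5E,8R)-3-(benzyloxy)-8-{[tert-butyl(diphenyl)silyl]oxymethyl}-5-chloro-3,4,7,8-tetrahydro-2H-oxocin-2-one, via (benzyloxy)ketene 11 (not isolated), via oxetanium enolate 12 (not isolated)
Conditions: 10 (3 equiv, added over 8 h), iPr2NEt (3.5 equiv), toluene, 70 °C
Reagents that add atoms: none
Why: Proposed new method: iPr2NEt converts 10 into ketene 11, the basic oxetane oxygen of 9 adds to the ketene carbonyl carbon anti to the benzyloxy group to give oxetanium enolate 12 with OBn cis to the oxide oxygen (new O–C bond), and the enolate carbon then bonds to the CH2 terminus of the 1-chlorovinyl group while the strained allylic C–O bond breaks (new C–C bond), a zwitterionic 3-oxonia [3,3] shift. The closest known reaction type is the Bellus–Claisen (ketene-Claisen) ring enlargement of 2-vinyl tetrahydrofurans and tetrahydropyrans with dichloroketene, together with the acyl-Claisen of allylic amines with alkoxyacetyl chlorides; an alkoxyketene has not been shown with an ether donor, and here the high basicity of the oxetane oxygen and the release of about 25 kcal/mol of ring strain are expected to pull the reversible ketene capture forward. The oxocene is closed by four-atom ring enlargement (four- to eight-membered) through a boat-like six-membered transition state, the hetero analogue of the cis-1,2-divinylcyclobutane to cycloocta-1,5-diene rearrangement, which can only deliver the ring-cis (5E) chloroalkene. The new C-3 stereocenter is controlled by chirality transfer from the allylic oxetane carbon: bonding is suprafacial on an enolate that carries H inside and OBn outside, so the trans-(2R,4R) oxetane should give the 3R lactone with OBn cis to CH2OTBDPS. The step needs the [3,3] path to win over ketene dimerisation, chloride opening of the acyloxonium ion and [1,2] collapse to a six-membered lactone; slow addition of 10 keeps the ketene concentration low, the ammonium chloride is insoluble in toluene, no Lewis acid is present, and the trans CH2OTBDPS group lies outside the forming ring.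

**Step 7**
Reactants: 13 (3R,5E,8R)-3-(benzyloxy)-8-{[tert-butyl(diphenyl)silyl]oxymethyl}-5-chloro-3,4,7,8-tetrahydro-2H-oxocin-2-one
Product: 14 (3R,5E,8R)-3-(benzyloxy)-8-{[tert-butyl(diphenyl)silyl]oxymethyl}-5-chloro-2-ethyl-3,4,7,8-tetrahydro-2H-oxocin-2-ol (anomeric mixture)
Conditions: EtMgBr (1.3 equiv), THF, −78 °C; aq NH4Cl at −78 °C
Reagents that add atoms: ethylmagnesium bromide, CC[Mg]Br
Why: Grignard addition to the lactone should stop at the hemiketal stage because the α-benzyloxy group chelates magnesium in the tetrahedral alkoxide (lactone to lactol mono-addition as in C-glycoside synthesis); the anomeric center is erased in the next step.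

**Step 8**
Reactants: 14 (3R,5E,8R)-3-(benzyloxy)-8-{[tert-butyl(diphenyl)silyl]oxymethyl}-5-chloro-2-ethyl-3,4,7,8-tetrahydro-2H-oxocin-2-ol
Product: 15 (2R,3R,5E,8R)-3-(benzyloxy)-8-{[tert-butyl(diphenyl)silyl]oxymethyl}-5-chloro-2-ethyl-3,4,7,8-tetrahydro-2H-oxocine
Conditions: Et3SiH (5 equiv), TMSOTf (0.3 equiv), CH2Cl2, −78 → −30 °C
Reagents that add atoms: none
Why: The Lewis acid ionises the hemiketal to the endocyclic oxocarbenium ion and Et3SiH delivers hydride (reductive etherification) anti to the adjacent benzyloxy group, which is also the face that leads to the 2,8-cis ether favoured for oxocanes and oxocenes, so C-2 (R) should form with ethyl cis to both neighbours.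

**Step 9**
Reactants: 15 (2R,3R,5E,8R)-3-(benzyloxy)-8-{[tert-butyl(diphenyl)silyl]oxymethyl}-5-chloro-2-ethyl-3,4,7,8-tetrahydro-2H-oxocine
Product: 16 (2R,3R,5E,8R)-8-{[tert-butyl(diphenyl)silyl]oxymethyl}-5-chloro-2-ethyl-3,4,7,8-tetrahydro-2H-oxocin-3-ol
Conditions: BCl3 (3 equiv), C6HMe5 (5 equiv), CH2Cl2, −78 °C; MeOH, aq NaHCO3
Reagents that add atoms: none
Why: BCl3 with pentamethylbenzene as a non-basic benzyl-cation scavenger should cleave the benzyl ether at −78 °C (Lewis-acid debenzylation) without touching the silyl ether, the ring alkene or the vinyl chloride.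

**Step 10**
Reactants: 16 (2R,3R,5E,8R)-8-{[tert-butyl(diphenyl)silyl]oxymethyl}-5-chloro-2-ethyl-3,4,7,8-tetrahydro-2H-oxocin-3-ol
Product: 17 (2R,3S,5E,8R)-3-bromo-8-{[tert-butyl(diphenyl)silyl]oxymethyl}-5-chloro-2-ethyl-3,4,7,8-tetrahydro-2H-oxocine
Conditions: CBr4 (3 equiv), P(n-Oct)3 (6 equiv), toluene, 70 °C
Reagents that add atoms: carbon tetrabromide, BrC(Br)(Br)Br
Why: Appel-type bromination displaces the oxyphosphonium ion by SN2, which should invert C-3 to S and place bromine trans to ethyl, as established for closely related 2-ethyl-oxocen-3-ols.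

**Step 11**
Reactants: 17 (2R,3S,5E,8R)-3-bromo-8-{[tert-butyl(diphenyl)silyl]oxymethyl}-5-chloro-2-ethyl-3,4,7,8-tetrahydro-2H-oxocine
Product: 18 [(2R,3S,5E,8R)-3-bromo-5-chloro-2-ethyl-3,4,7,8-tetrahydro-2H-oxocin-8-yl]methanol
Conditions: Bu4NF/AcOH (1:1, 3 equiv), THF, 0 °C → rt
Reagents that add atoms: none
Why: Fluoride cleaves the silyl ether, and the acetic acid buffer should suppress E2 loss of the secondary bromide.

**Step 12**
Reactants: 18 [(2R,3S,5E,8R)-3-bromo-5-chloro-2-ethyl-3,4,7,8-tetrahydro-2H-oxocin-8-yl]methanol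
Product: 19 (2R,3S,5E,8R)-3-bromo-5-chloro-2-ethyl-3,4,7,8-tetrahydro-2H-oxocine-8-carbaldehyde
Conditions: Dess–Martin periodinane, CH2Cl2, 0 °C → rt; used crude
Reagents that add atoms: none
Why: Dess–Martin oxidation gives the α-alkoxy aldehyde under non-basic conditions that should not epimerise C-8.

**Step 13**
Reactants: 19 (2R,3S,5E,8R)-3-bromo-5-chloro-2-ethyl-3,4,7,8-tetrahydro-2H-oxocine-8-carbaldehyde; 20 3-chloroprop-1-ene (allyl chloride)
Product: 22 (1S,2S)-1-[(2R,3S,5E,8R)-3-bromo-5-chloro-2-ethyl-3,4,7,8-tetrahydro-2H-oxocin-8-yl]-2-chlorobut-3-en-1-ol, via (Z)-(3-chloroallyl)diisopinocampheylborane 21 (not isolated)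
Conditions: 20 (2 equiv), (+)-Ipc2BOMe (1.8 equiv), LiN(c-Hex)2 (2 equiv), Et2O/THF, −95 °C; BF3·OEt2 (2.5 equiv); 19, −95 °C, 4 h; ethanolamine, rt
Reagents that add atoms: none
Why: (Z)-γ-Chloroallylboration through a closed chair transition state should give chlorine and hydroxyl syn, and the isopinocampheyl groups derived from (−)-α-pinene direct attack to the Re face of the aldehyde, giving the (1S,2S) chlorohydrin by reagent control against the Felkin bias of the α-alkoxy aldehyde (a mismatched pairing); the ethanolamine work-up avoids base, so the chlorohydrin should not close to the vinyl epoxide.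

**Step 14**
Reactants: 22 (1S,2S)-1-[(2R,3S,5E,8R)-3-bromo-5-chloro-2-ethyl-3,4,7,8-tetrahydro-2H-oxocin-8-yl]-2-chlorobut-3-en-1-ol
Product: 23 (1S,2S)-1-[(2R,3S,5E,8R)-3-bromo-5-chloro-2-ethyl-3,4,7,8-tetrahydro-2H-oxocin-8-yl]-2-chlorobut-3-en-1-yl acetate
Conditions: Ac2O, pyridine, DMAP (cat.), CH2Cl2, 0 °C → rt
Reagents that add atoms: acetic anhydride, CC(=O)OC(C)=O
Why: DMAP-catalysed acetylation of the secondary alcohol is mild enough that the allylic chloride should be left intact.

**Step 15**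
Reactants: 23 (1S,2S)-1-[(2R,3S,5E,8R)-3-bromo-5-chloro-2-ethyl-3,4,7,8-tetrahydro-2H-oxocin-8-yl]-2-chlorobut-3-en-1-yl acetate; 24 trimethyl(but-3-en-1-yn-1-yl)silane
Product: 25 (1S,2S,3Z)-1-[(2R,3S,5E,8R)-3-bromo-5-chloro-2-ethyl-3,4,7,8-tetrahydro-2H-oxocin-8-yl]-2-chloro-6-(trimethylsilyl)hex-3-en-5-yn-1-yl acetate
Conditions: 24 (5 equiv), second-generation Grubbs catalyst (10 mol %), CH2Cl2, 40 °C
Reagents that add atoms: none
Why: Cross-metathesis of a terminal alkene with a conjugated enyne is known to favour the Z-enyne through the alkynyl-substituted ruthenacyclobutane, and the trisubstituted ring chloroalkene should be inert to the catalyst.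

**Step 16**
Reactants: 25 (1S,2S,3Z)-1-[(2R,3S,5E,8R)-3-bromo-5-chloro-2-ethyl-3,4,7,8-tetrahydro-2H-oxocin-8-yl]-2-chloro-6-(trimethylsilyl)hex-3-en-5-yn-1-yl acetate
Product: 26 (1S,2S,3Z)-1-[(2R,3S,5E,8R)-3-bromo-5-chloro-2-ethyl-3,4,7,8-tetrahydro-2H-oxocin-8-yl]-2-chlorohex-3-en-5-yn-1-yl acetate (CNP0228902.1)
Conditions: Bu4NF/AcOH (1:1), THF, −20 → 0 °C
Reagents that add atoms: none
Why: Fluoride removes the alkynyl silyl group rapidly at low temperature, and the acetic acid buffer should protect the acetate and the allylic chloride.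

**Compound list**

1 | ethyl (3S)-4-chloro-3-hydroxybutanoate | CCOC(=O)C[C@H](O)CCl | starting material
2 | (3S)-4-chloro-3-hydroxy-N-methoxy-N-methylbutanamide | CON(C)C(=O)C[C@H](O)CCl | intermediate
3 | chloroethene (vinyl chloride) | C=CCl | starting material
4 | 1-chloro-1-lithioethene | [Li]C(Cl)=C | intermediate
5 | (5S)-2,6-dichloro-5-hydroxyhex-1-en-3-one | C=C(Cl)C(=O)C[C@H](O)CCl | intermediate
6 | (3R,5S)-2,6-dichlorohex-1-ene-3,5-diol | C=C(Cl)[C@H](O)C[C@H](O)CCl | intermediate
7 | (3R)-2-chloro-4-[(2S)-oxiran-2-yl]but-1-en-3-ol | C=C(Cl)[C@H](O)C[C@H]1CO1 | intermediate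
8 | [(2R,4R)-4-(1-chloroethenyl)oxetan-2-yl]methanol | OC[C@H]1C[C@H](C(Cl)=C)O1 | intermediate
9 | tert-butyl{[(2R,4R)-4-(1-chloroethenyl)oxetan-2-yl]methoxy}diphenylsilane | CC(C)(C)[Si](OC[C@H]1C[C@H](C(Cl)=C)O1)(c1ccccc1)c1ccccc1 | intermediate
10 | (benzyloxy)acetyl chloride | O=C(Cl)COCc1ccccc1 | starting material
11 | (benzyloxy)ketene [2-(benzyloxy)ethenone] | O=C=COCc1ccccc1 | intermediate
12 | 2-(benzyloxy)-1-[(2R,4R)-2-{[tert-butyl(diphenyl)silyl]oxymethyl}-4-(1-chloroethenyl)oxetan-1-ium-1-yl]ethen-1-olate (OBn cis to the oxide oxygen) | [O-]/C(=C\OCc1ccccc1)[O+]1[C@@H](C(Cl)=C)C[C@@H]1CO[Si](C(C)(C)C)(c1ccccc1)c1ccccc1 | intermediate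
13 | (3R,5E,8R)-3-(benzyloxy)-8-{[tert-butyl(diphenyl)silyl]oxymethyl}-5-chloro-3,4,7,8-tetrahydro-2H-oxocin-2-one | CC(C)(C)[Si](OC[C@H]1C/C=C(/Cl)C[C@@H](OCc2ccccc2)C(=O)O1)(c1ccccc1)c1ccccc1 | intermediate
14 | (3R,5E,8R)-3-(benzyloxy)-8-{[tert-butyl(diphenyl)silyl]oxymethyl}-5-chloro-2-ethyl-3,4,7,8-tetrahydro-2H-oxocin-2-ol (anomeric mixture) | CC(C)(C)[Si](OC[C@H]1C/C=C(/Cl)C[C@@H](OCc2ccccc2)C(O)(CC)O1)(c1ccccc1)c1ccccc1 | intermediate
15 | (2R,3R,5E,8R)-3-(benzyloxy)-8-{[tert-butyl(diphenyl)silyl]oxymethyl}-5-chloro-2-ethyl-3,4,7,8-tetrahydro-2H-oxocine | CC(C)(C)[Si](OC[C@H]1C/C=C(/Cl)C[C@@H](OCc2ccccc2)[C@@H](CC)O1)(c1ccccc1)c1ccccc1 | intermediate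
16 | (2R,3R,5E,8R)-8-{[tert-butyl(diphenyl)silyl]oxymethyl}-5-chloro-2-ethyl-3,4,7,8-tetrahydro-2H-oxocin-3-ol | CC(C)(C)[Si](OC[C@H]1C/C=C(/Cl)C[C@@H](O)[C@@H](CC)O1)(c1ccccc1)c1ccccc1 | intermediate
17 | (2R,3S,5E,8R)-3-bromo-8-{[tert-butyl(diphenyl)silyl]oxymethyl}-5-chloro-2-ethyl-3,4,7,8-tetrahydro-2H-oxocine | CC(C)(C)[Si](OC[C@H]1C/C=C(/Cl)C[C@H](Br)[C@@H](CC)O1)(c1ccccc1)c1ccccc1 | intermediate
18 | [(2R,3S,5E,8R)-3-bromo-5-chloro-2-ethyl-3,4,7,8-tetrahydro-2H-oxocin-8-yl]methanol | OC[C@H]1C/C=C(/Cl)C[C@H](Br)[C@@H](CC)O1 | intermediate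
19 | (2R,3S,5E,8R)-3-bromo-5-chloro-2-ethyl-3,4,7,8-tetrahydro-2H-oxocine-8-carbaldehyde | O=C[C@H]1C/C=C(/Cl)C[C@H](Br)[C@@H](CC)O1 | intermediate
20 | 3-chloroprop-1-ene (allyl chloride) | C=CCCl | starting material
21 | [(2Z)-3-chloroprop-2-en-1-yl]bis[(1S,2R,3S,5S)-2,6,6-trimethylbicyclo[3.1.1]hept-3-yl]borane | Cl/C=C\CB([C@H]1C[C@H]2C[C@@H]([C@@H]1C)C2(C)C)[C@H]1C[C@H]2C[C@@H]([C@@H]1C)C2(C)C | intermediate
22 | (1S,2S)-1-[(2R,3S,5E,8R)-3-bromo-5-chloro-2-ethyl-3,4,7,8-tetrahydro-2H-oxocin-8-yl]-2-chlorobut-3-en-1-ol | C=C[C@H](Cl)[C@@H](O)[C@H]1C/C=C(/Cl)C[C@H](Br)[C@@H](CC)O1 | intermediate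
23 | (1S,2S)-1-[(2R,3S,5E,8R)-3-bromo-5-chloro-2-ethyl-3,4,7,8-tetrahydro-2H-oxocin-8-yl]-2-chlorobut-3-en-1-yl acetate | C=C[C@H](Cl)[C@@H](OC(C)=O)[C@H]1C/C=C(/Cl)C[C@H](Br)[C@@H](CC)O1 | intermediate
24 | trimethyl(but-3-en-1-yn-1-yl)silane | C=CC#C[Si](C)(C)C | starting material
25 | (1S,2S,3Z)-1-[(2R,3S,5E,8R)-3-bromo-5-chloro-2-ethyl-3,4,7,8-tetrahydro-2H-oxocin-8-yl]-2-chloro-6-(trimethylsilyl)hex-3-en-5-yn-1-yl acetate | C[Si](C)(C)C#C/C=C\[C@H](Cl)[C@@H](OC(C)=O)[C@H]1C/C=C(/Cl)C[C@H](Br)[C@@H](CC)O1 | intermediate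
26 | (1S,2S,3Z)-1-[(2R,3S,5E,8R)-3-bromo-5-chloro-2-ethyl-3,4,7,8-tetrahydro-2H-oxocin-8-yl]-2-chlorohex-3-en-5-yn-1-yl acetate | C#C/C=C\[C@H](Cl)[C@@H](OC(C)=O)[C@H]1C/C=C(/Cl)C[C@H](Br)[C@@H](CC)O1 | target

**Step count and risks**

Total step count: 16. Longest linear sequence: 16 steps (from 1).

Steps most likely to fail:

1. Step 6 (proposed new method). The ether oxygen may capture the weakly electrophilic alkoxyketene more slowly than the ketene condenses with itself, or chloride may open the acyloxonium ion before the sigmatropic shift. The fallback sets out from 9 and returns at 13; it uses the ketene for which this ring enlargement of 2-alkenyl cyclic ethers is established and introduces the C-3 oxygen afterwards. Slow generation of dichloroketene F1 (Cl2CHCOCl, Et3N, Et2O) in the presence of 9 should give (5E,8R)-8-{[tert-butyl(diphenyl)silyl]oxymethyl}-3,3,5-trichloro-3,4,7,8-tetrahydro-2H-oxocin-2-one F2. Zn dust in AcOH removes both α-chlorines to give (5E,8R)-8-{[tert-butyl(diphenyl)silyl]oxymethyl}-5-chloro-3,4,7,8-tetrahydro-2H-oxocin-2-one F3. Enolisation with KN(SiMe3)2 at −78 °C and oxidation with the matching enantiomer of (10-camphorsulfonyl)oxaziridine should give (3R,5E,8R)-8-{[tert-butyl(diphenyl)silyl]oxymethyl}-5-chloro-3-hydroxy-3,4,7,8-tetrahydro-2H-oxocin-2-one F4. Benzylation with benzyl 2,2,2-trichloroacetimidate and catalytic TfOH then gives 13.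

2. Step 8. Hydride may be delivered to the wrong face of the eight-membered oxocarbenium ion (2,8-trans ether), or the ion may lose a proton to the enol ether. The fallback sets out from 13 and returns at 15; it exchanges the roles of hydride and ethyl, so that the same facial preference would now place ethyl on the required face. Reductive acetylation of 13 (i-Bu2AlH, CH2Cl2, −78 °C; then Ac2O, pyridine, DMAP) should give (3R,5E,8R)-3-(benzyloxy)-8-{[tert-butyl(diphenyl)silyl]oxymethyl}-5-chloro-3,4,7,8-tetrahydro-2H-oxocin-2-yl acetate F5. Ionisation with TMSOTf in the presence of Et2Zn (CH2Cl2, −78 °C) then transfers ethyl to the oxocarbenium ion to give 15.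

3. Step 15. The alkene next to the allylic chloride may turn over poorly, and Z/E selectivity may erode in the enyne cross-metathesis. The fallback sets out from 23 and returns at 25; it builds the Z-enyne by olefination and coupling. Oxidative cleavage of the monosubstituted alkene (OsO4 cat., NaIO4, 2,6-lutidine, dioxane/H2O; the chloro-substituted ring alkene reacts far more slowly) should give (1S,2R)-1-[(2R,3S,5E,8R)-3-bromo-5-chloro-2-ethyl-3,4,7,8-tetrahydro-2H-oxocin-8-yl]-2-chloro-3-oxopropyl acetate F6. Stork–Zhao olefination ([Ph3PCH2I]I, NaN(SiMe3)2, THF/DMPU, −78 °C) gives (1S,2S,3Z)-1-[(2R,3S,5E,8R)-3-bromo-5-chloro-2-ethyl-3,4,7,8-tetrahydro-2H-oxocin-8-yl]-2-chloro-4-iodobut-3-en-1-yl acetate F7. Sonogashira coupling with trimethylsilylacetylene (Pd(PPh3)4, CuI, i-Pr2NH, rt) then gives 25.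

**Further compounds**

F1 | step 6 | dichloroketene (2,2-dichloroethenone) | O=C=C(Cl)Cl
F2 | step 6 | (5E,8R)-8-{[tert-butyl(diphenyl)silyl]oxymethyl}-3,3,5-trichloro-3,4,7,8-tetrahydro-2H-oxocin-2-one | CC(C)(C)[Si](OC[C@H]1C/C=C(/Cl)CC(Cl)(Cl)C(=O)O1)(c1ccccc1)c1ccccc1
F3 | step 6 | (5E,8R)-8-{[tert-butyl(diphenyl)silyl]oxymethyl}-5-chloro-3,4,7,8-tetrahydro-2H-oxocin-2-one | CC(C)(C)[Si](OC[C@H]1C/C=C(/Cl)CCC(=O)O1)(c1ccccc1)c1ccccc1
F4 | step 6 | (3R,5E,8R)-8-{[tert-butyl(diphenyl)silyl]oxymethyl}-5-chloro-3-hydroxy-3,4,7,8-tetrahydro-2H-oxocin-2-one | CC(C)(C)[Si](OC[C@H]1C/C=C(/Cl)C[C@@H](O)C(=O)O1)(c1ccccc1)c1ccccc1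
F5 | step 8 | (3R,5E,8R)-3-(benzyloxy)-8-{[tert-butyl(diphenyl)silyl]oxymethyl}-5-chloro-3,4,7,8-tetrahydro-2H-oxocin-2-yl acetate | CC(C)(C)[Si](OC[C@H]1C/C=C(/Cl)C[C@@H](OCc2ccccc2)C(OC(C)=O)O1)(c1ccccc1)c1ccccc1
F6 | step 15 | (1S,2R)-1-[(2R,3S,5E,8R)-3-bromo-5-chloro-2-ethyl-3,4,7,8-tetrahydro-2H-oxocin-8-yl]-2-chloro-3-oxopropyl acetate | O=C[C@H](Cl)[C@@H](OC(C)=O)[C@H]1C/C=C(/Cl)C[C@H](Br)[C@@H](CC)O1
F7 | step 15 | (1S,2S,3Z)-1-[(2R,3S,5E,8R)-3-bromo-5-chloro-2-ethyl-3,4,7,8-tetrahydro-2H-oxocin-8-yl]-2-chloro-4-iodobut-3-en-1-yl acetate | I/C=C\[C@H](Cl)[C@@H](OC(C)=O)[C@H]1C/C=C(/Cl)C[C@H](Br)[C@@H](CC)O1
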